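**Strategy**

Ring B is a 4,4-disubstituted cyclohexa-2,5-dienone (eremophilane numbering: C1 carries the angelate, C5 the angular methyl, C8 the ketone, C10 is the sp2 ring-fusion carbon). C5 is the α-carbon of a latent aldehyde (C6) and C10 the β-carbon of the C8 enone, so the bond C5–C10 is a Michael bond and C6=C7 an aldol-condensation bond. One acid-mediated operation on an acyclic ynone acetal closes ring A by the Michael bond C5–C10 and ring B by C6=C7, setting quaternary C5 from C4. C4 comes from (S)-citronellal, C11 from (S)-methylsuccinate; C1 is set afterwards by axial γ-hydroxylation.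

Key step: step 10

Remark: eremophilane atom numbers (C1–C15) are used throughout; (S)-citronellal and dimethyl (S)-methylsuccinate are taken as commercial materials of high enantiomeric purity.

**Route**

Step 1
Reactants: 1 (S)-citronellal
Product: 2 (3S)-3,7-dimethyl-2-methylideneoct-6-enal
Conditions: 37% aq. HCHO, pyrrolidine (10 mol%), propionic acid (10 mol%), i-PrOH, 45 °C
Reagents that add atoms: formaldehyde C=O
Why: Organocatalytic α-methylenation (Mannich condensation and amine elimination via the aldehyde enamine) adds the future C14 carbon at C5, and the C4 stereocentre lies outside the enamine/iminium system and should keep its configuration.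

Step 2
Reactants: 2 (3S)-3,7-dimethyl-2-methylideneoct-6-enal
Product: 3 (3S)-2,3,7-trimethyloct-6-enal
Conditions: diethyl 2,6-dimethyl-1,4-dihydropyridine-3,5-dicarboxylate (1.1 equiv), dibenzylammonium trifluoroacetate (5 mol%), THF, rt
Reagents that add atoms: none
Why: Iminium-catalysed transfer hydrogenation with a Hantzsch ester should reduce only the conjugated 1,1-disubstituted C=C; the new α-centre (C5) forms as a mixture, which does not matter because it is enolised in the key step.

Step 3
Reactants: 3 (3S)-2,3,7-trimethyloct-6-enal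
Product: 4 (6S)-8,8-dimethoxy-2,6,7-trimethyloct-2-ene
Conditions: HC(OMe)3, TsOH·H2O (1 mol%), MeOH, rt; NaHCO3 quench
Reagents that add atoms: trimethyl orthoformate COC(OC)OC
Why: Acid-catalysed acetalisation masks the aldehyde for the ozonolysis, iodination and acetylide steps.

Step 4
Reactants: 4 (6S)-8,8-dimethoxy-2,6,7-trimethyloct-2-ene
Product: 6 (4S)-6,6-dimethoxy-4,5-dimethylhexan-1-ol, via acetal aldehyde 5 (not isolated)
Conditions: O3, CH2Cl2/MeOH 4:1, −78 °C; then NaBH4, −78 to 0 °C
Reagents that add atoms: ozone [O-][O+]=O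
Why: Ozonolysis of the only alkene with reductive NaBH4 work-up should give the primary alcohol at C1 while the acetal is inert.

Step 5
Reactants: 6 (4S)-6,6-dimethoxy-4,5-dimethylhexan-1-ol
Product: 7 (3S)-6-iodo-1,1-dimethoxy-2,3-dimethylhexane
Conditions: I2, PPh3, imidazole, CH2Cl2, 0 °C to rt
Reagents that add atoms: iodine II
Why: Appel-type iodination of the primary alcohol, with imidazole keeping the medium non-acidic for the acetal.

Step 6
Reactants: 7 (3S)-6-iodo-1,1-dimethoxy-2,3-dimethylhexane
Product: 8 (6S)-8,8-dimethoxy-6,7-dimethyloct-1-yne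
Conditions: LiC≡CH·H2NCH2CH2NH2, DMSO, 15 °C to rt
Reagents that add atoms: lithium acetylide ethylenediamine complex [Li]C#C.NCCN
Why: SN2 alkylation of lithium acetylide by the primary iodide installs C10 and C9 as a terminal alkyne.

Step 7
Reactants: 9 dimethyl (2S)-2-methylbutanedioate
Product: 10 (3S)-4-methoxy-3-methyl-4-oxobutanoic acid
Conditions: pig liver esterase, 0.1 M phosphate buffer pH 7.5, 25 °C; acidify to pH 2, extract
Reagents that add atoms: water O
Why: Esterase-mediated regioselective monohydrolysis, in which the unbranched CH2CO2Me ester should be cleaved in preference to the α-branched ester at a pH where the C11 stereocentre cannot epimerise.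

Step 8
Reactants: 10 (3S)-4-methoxy-3-methyl-4-oxobutanoic acid
Product: 11 methyl (2S)-4-chloro-2-methyl-4-oxobutanoate
Conditions: (COCl)2, DMF (cat.), CH2Cl2, 0 °C to rt; used crude
Reagents that add atoms: oxalyl chloride ClC(=O)C(Cl)=O
Why: Acid chloride formation by Vilsmeier-type activation; the stereocentre is β to the acyl chloride and is not enolised.

Step 9
Reactants: 8 (6S)-8,8-dimethoxy-6,7-dimethyloct-1-yne; 11 methyl (2S)-4-chloro-2-methyl-4-oxobutanoate
Product: 12 methyl (2S,10S)-12,12-dimethoxy-2,10,11-trimethyl-4-oxododec-5-ynoate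
Conditions: PdCl2(PPh3)2 (2 mol%), CuI (4 mol%), Et3N (1.3 equiv), THF, rt
Reagents that add atoms: none
Why: Acyl Sonogashira coupling forms the C8–C9 bond of the ynone under weakly basic conditions that should leave the acetal, the ester and the α-ester stereocentre untouched.

Step 10
Reactants: 12 methyl (2S,10S)-12,12-dimethoxy-2,10,11-trimethyl-4-oxododec-5-ynoate
Product: 16 methyl (2S)-2-[(8S,8aS)-8,8a-dimethyl-3-oxo-3,5,6,7,8,8a-hexahydronaphthalen-2-yl]propanoate, via ynone aldehyde 13 (not isolated), via Michael adduct 14 (not isolated), via aldol adduct 15 (not isolated)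
Conditions: TsOH·H2O (0.3 equiv), wet toluene (0.01 M), 25 °C then 75 °C
Reagents that add atoms: none
Why: Acid unmasks aldehyde 13, whose enol should add to the acid-activated ynone at C10 in a 6-exo-dig Michael closure that forms the C5–C10 bond and ring A (14); acid-mediated E/Z equilibration of the enone through its C1 dienol, a 6-(enolendo)-exo-trig aldol addition of the C7 enol to the neopentyl aldehyde C6 (15) and dehydration then close ring B as the cross-conjugated dienone. The closest known reaction type is the Robinson-type annulation of α-branched aldehydes with alkynyl ketones to 4,4-disubstituted cyclohexa-2,5-dienones, run here under Brønsted acid with the Michael step intramolecular. The only new stereocentre is quaternary C5, set in the Michael step by the adjacent C4 stereocentre through a chair-like transition state in which the C4 methyl is equatorial with its C–H near the enol plane (A(1,3) strain) and the enol carbon C6 is synclinal to the ynone, held by an O–H···O=C8 hydrogen bond, so that the C5 methyl becomes axial and cis to the C4 methyl. The step needs this facial selectivity, C- over O-attack and the Z enone for the aldol closure; the first rests on the C4 stereocentre, the second on the six-membered exo closure, and the third on equilibration drained by the irreversible condensation. C11 is α only to an ester and should not enolise under TsOH, and quaternary C5 blocks aromatisation.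

Step 11
Reactants: 16 methyl (2S)-2-[(8S,8aS)-8,8a-dimethyl-3-oxo-3,5,6,7,8,8a-hexahydronaphthalen-2-yl]propanoate
Product: 17 methyl (2S)-2-[(8S,8aS)-3-{[tert-butyl(dimethyl)silyl]oxy}-8,8a-dimethyl-6,7,8,8a-tetrahydronaphthalen-2-yl]propanoate
Conditions: TBSOTf (1.2 equiv), Et3N (2 equiv), CH2Cl2, 0 °C
Reagents that add atoms: tert-butyldimethylsilyl trifluoromethanesulfonate CC(C)(C)[Si](C)(C)OS(=O)(=O)C(F)(F)F
Why: Soft enolisation, in which O-silylation gives a pentadienyl-type cation whose only adjacent hydrogens are at C1, so the extended silyl trienol ether should form and the C11 ester α-hydrogen, attached to the nodal carbon C7, is not acidified.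

Step 12
Reactants: 17 methyl (2S)-2-[(8S,8aS)-3-{[tert-butyl(dimethyl)silyl]oxy}-8,8a-dimethyl-6,7,8,8a-tetrahydronaphthalen-2-yl]propanoate
Product: 18 methyl (2S)-2-[(5R,8S,8aS)-5-hydroxy-8,8a-dimethyl-3-oxo-3,5,6,7,8,8a-hexahydronaphthalen-2-yl]propanoate
Conditions: mCPBA (1.05 equiv), CH2Cl2, −40 to 0 °C; aq. Na2S2O3/NaHCO3 work-up
Reagents that add atoms: mCPBA OOC(=O)c1cccc(Cl)c1
Why: Rubottom-type γ-hydroxylation, in which the peracid should attack the terminal C1=C10 bond of the silyl trienol ether along the axial trajectory on the face of the angular methyl (as in 6β-hydroxylation of steroidal dienol ethers), and epoxide opening with loss of silicon restores the dienone and sets C1 (R), cis to the C5 methyl.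

Step 13
Reactants: 18 methyl (2S)-2-[(5R,8S,8aS)-5-hydroxy-8,8a-dimethyl-3-oxo-3,5,6,7,8,8a-hexahydronaphthalen-2-yl]propanoate
Product: 19 methyl (2S)-2-[(5R,8S,8aS)-8,8a-dimethyl-5-{[(2Z)-2-methylbut-2-enoyl]oxy}-3-oxo-3,5,6,7,8,8a-hexahydronaphthalen-2-yl]propanoate
Conditions: angelic acid (3 equiv), 2,4,6-trichlorobenzoyl chloride (3 equiv), Et3N (6 equiv), toluene, rt, 2 h; then 18, 75 °C
Reagents that add atoms: angelic acid C/C=C(/C)C(=O)O
Why: Yamaguchi esterification through the mixed anhydride made in the flask, in which the alcohol attacks the less hindered angeloyl carbonyl and the absence of DMAP should suppress Z-to-E isomerisation to the tiglate.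

**Compound list**

1 | (S)-citronellal, (3S)-3,7-dimethyloct-6-enal | CC(C)=CCC[C@H](C)CC=O | starting material
2 | (3S)-3,7-dimethyl-2-methylideneoct-6-enal | CC(C)=CCC[C@H](C)C(=C)C=O | intermediate
3 | (3S)-2,3,7-trimethyloct-6-enal (both C2 epimers) | CC(C)=CCC[C@H](C)C(C)C=O | intermediate
4 | (6S)-8,8-dimethoxy-2,6,7-trimethyloct-2-ene (both C7 epimers) | CC(C)=CCC[C@H](C)C(C)C(OC)OC | intermediate
5 | (4S)-6,6-dimethoxy-4,5-dimethylhexanal | O=CCC[C@H](C)C(C)C(OC)OC | intermediate (not isolated)
6 | (4S)-6,6-dimethoxy-4,5-dimethylhexan-1-ol | OCCC[C@H](C)C(C)C(OC)OC | intermediate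
7 | (3S)-6-iodo-1,1-dimethoxy-2,3-dimethylhexane | ICCC[C@H](C)C(C)C(OC)OC | intermediate
8 | (6S)-8,8-dimethoxy-6,7-dimethyloct-1-yne | C#CCCC[C@H](C)C(C)C(OC)OC | intermediate
9 | dimethyl (2S)-2-methylbutanedioate, dimethyl (S)-methylsuccinate | COC(=O)[C@@H](C)CC(=O)OC | starting material
10 | (3S)-4-methoxy-3-methyl-4-oxobutanoic acid | COC(=O)[C@@H](C)CC(=O)O | intermediate
11 | methyl (2S)-4-chloro-2-methyl-4-oxobutanoate | COC(=O)[C@@H](C)CC(=O)Cl | intermediate
12 | methyl (2S,10S)-12,12-dimethoxy-2,10,11-trimethyl-4-oxododec-5-ynoate (both C11 epimers) | COC(=O)[C@@H](C)CC(=O)C#CCCC[C@H](C)C(C)C(OC)OC | intermediate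
13 | methyl (2S,10S)-2,10,11-trimethyl-4,12-dioxododec-5-ynoate | COC(=O)[C@@H](C)CC(=O)C#CCCC[C@H](C)C(C)C=O | intermediate (not isolated)
14 | methyl (2S,5Z)-5-[(2R,3S)-2-formyl-2,3-dimethylcyclohexylidene]-2-methyl-4-oxopentanoate | COC(=O)[C@@H](C)CC(=O)/C=C1/CCC[C@H](C)[C@@]1(C)C=O | intermediate (not isolated)
15 | methyl (2S)-2-[(8S,8aR)-1-hydroxy-8,8a-dimethyl-3-oxo-1,2,3,5,6,7,8,8a-octahydronaphthalen-2-yl]propanoate (ring C1 and C2 as formed) | COC(=O)[C@@H](C)C1C(O)[C@]2(C)[C@@H](C)CCCC2=CC1=O | intermediate (not isolated)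
16 | methyl (2S)-2-[(8S,8aS)-8,8a-dimethyl-3-oxo-3,5,6,7,8,8a-hexahydronaphthalen-2-yl]propanoate | C1CC[C@H](C)[C@@]2(C)C=C([C@H](C)C(=O)OC)C(=O)C=C12 | intermediate
17 | methyl (2S)-2-[(8S,8aS)-3-{[tert-butyl(dimethyl)silyl]oxy}-8,8a-dimethyl-6,7,8,8a-tetrahydronaphthalen-2-yl]propanoate | C1=C2C=C(O[Si](C)(C)C(C)(C)C)C([C@H](C)C(=O)OC)=C[C@]2(C)[C@@H](C)CC1 | intermediate
18 | methyl (2S)-2-[(5R,8S,8aS)-5-hydroxy-8,8a-dimethyl-3-oxo-3,5,6,7,8,8a-hexahydronaphthalen-2-yl]propanoate | O[C@@H]1CC[C@H](C)[C@@]2(C)C=C([C@H](C)C(=O)OC)C(=O)C=C12 | intermediate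
19 | methyl (2S)-2-[(5R,8S,8aS)-8,8a-dimethyl-5-{[(2Z)-2-methylbut-2-enoyl]oxy}-3-oxo-3,5,6,7,8,8a-hexahydronaphthalen-2-yl]propanoate | C/C=C(/C)C(=O)O[C@@H]1CC[C@H](C)[C@@]2(C)C=C([C@H](C)C(=O)OC)C(=O)C=C12 | target

**Step count and risks**

Total step count: 13. Longest linear sequence: 11 (steps 1–6 and 9–13, from (S)-citronellal).

Steps most likely to fail:

1. Step 10 (key step). The Michael ring closure may show poor facial selectivity if the enol attacks through an extended instead of the hydrogen-bonded synclinal arrangement. The ynone may also be hydrated, or E/Z equilibration may lag behind decomposition. Fallback, setting out from 12 and returning at 16: the acetal is cleaved under mild conditions (pyridinium p-toluenesulfonate, acetone/H2O, 40 °C) and the ynone aldehyde 13 is isolated. Heating 13 in degassed toluene (sealed tube, about 170 °C, trace of 2,6-di-tert-butyl-4-methylphenol) should bring about a thermal Conia-ene reaction. In this concerted intramolecular ene reaction the enol hydrogen is delivered to C9, which forces C6 synclinal to the alkyne and so should give the same C5 configuration. The product is the E-configured cyclohexylidene keto aldehyde, methyl (2S,5E)-5-[(2R,3S)-2-formyl-2,3-dimethylcyclohexylidene]-2-methyl-4-oxopentanoate F1. With the ynone gone, pyrrolidinium acetate in benzene at 60 °C should equilibrate the enone geometry by reversible conjugate addition and effect the aldol condensation to 16.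

2. Step 12. The peracid may attack C9 instead of C1, approach from the face anti to the angular methyl, or the silyl ether may be protodesilylated before oxidation.

3. Step 13. The angeloyl group may isomerise to tigloyl during activation, and acylation of the hindered axial alcohol may be slow. Fallback, setting out from 18 and returning at 19: esterification with 2-[bis(2,2,2-trifluoroethoxy)phosphoryl]propanoic acid (DCC, DMAP, CH2Cl2) should give the phosphonate ester methyl (2S)-2-[(5R,8S,8aS)-5-({2-[bis(2,2,2-trifluoroethoxy)phosphoryl]propanoyl}oxy)-8,8a-dimethyl-3-oxo-3,5,6,7,8,8a-hexahydronaphthalen-2-yl]propanoate F2. Still–Gennari olefination with acetaldehyde (KHMDS, 18-crown-6, THF, −78 °C) should then build the Z-configured 2-methylbut-2-enoate on the molecule and give 19.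

**Further compounds**

F1 | step 10 | methyl (2S,5E)-5-[(2R,3S)-2-formyl-2,3-dimethylcyclohexylidene]-2-methyl-4-oxopentanoate | COC(=O)[C@@H](C)CC(=O)/C=C1\CCC[C@H](C)[C@@]1(C)C=O
F2 | step 13 | methyl (2S)-2-[(5R,8S,8aS)-5-({2-[bis(2,2,2-trifluoroethoxy)phosphoryl]propanoyl}oxy)-8,8a-dimethyl-3-oxo-3,5,6,7,8,8a-hexahydronaphthalen-2-yl]propanoate | CC(C(=O)O[C@@H]1CC[C@H](C)[C@@]2(C)C=C([C@H](C)C(=O)OC)C(=O)C=C12)P(=O)(OCC(F)(F)F)OCC(F)(F)F
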